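**Assumptions**
- 2,6-Dimethoxyphenol reacts with electrophiles para to the OH, as in syringol/formaldehyde condensations.
- The (R)-diarylprolinol silyl ether gives the syn-(2R,3S) adduct by the usual facial model for this catalyst class. If the opposite sense is seen, the (S)-catalyst is used.
- The target (2S,3R,4R,5S) is the all-trans, C2-symmetric 2,5-diaryl-3,4-bis(hydroxymethyl)tetrahydrofuran.

**Retrosynthesis**
1. The target comes from hydrogenolysis of the bis-benzyl ether of the target.
2. That ether comes from a one-pot double Friedel–Crafts C-arylation and cyclodehydrative etherification of the C2-symmetric bis(dimethyl acetal) with 2 equiv of syringol. The THF ring and both benzylic stereocenters form here under thermodynamic all-trans control.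
3. The bis-acetal comes from acetalization and Nef reaction (in MeOH) of the Michael adduct.
4. The adduct comes from the enamine-catalyzed Michael addition of 3-(benzyloxy)propanal to the γ-benzyloxy nitroalkene. This sets the trans C3/C4 stereocenters. The nitroalkene is made from 2-(benzyloxy)acetaldehyde and nitromethane (Henry reaction, then dehydration).

**Route**

**Step 1**
- Reactants: 1 (2-(benzyloxy)acetaldehyde), 2 (nitromethane)
- Product: 3 ((±)-1-(benzyloxy)-3-nitropropan-2-ol)
- Conditions: MeNO2 (5 equiv), K2CO3 (10 mol %), THF, 0 °C → rt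
- Reagents that add atoms: nitromethane, C[N+](=O)[O-]
- Why: Henry (nitroaldol) reaction. The carbinol stereocenter is destroyed in step 2, so it is left racemic.

**Step 2**
- Reactants: 3
- Product: 4 ((E)-{[(3-nitroprop-2-en-1-yl)oxy]methyl}benzene, the (E)-γ-benzyloxy nitroalkene)
- Conditions: MsCl (1.1 equiv), Et3N (2.5 equiv), CH2Cl2, −20 → 0 °C
- Reagents that add atoms: none (the mesylate is lost)
- Why: mesylation followed by E1cB elimination gives the conjugated (E)-nitroalkene.

**Step 3**
- Reactants: 4, 5 (3-(benzyloxy)propanal, 2 equiv), 6 ((R)-diphenylprolinol trimethylsilyl ether, 10 mol %)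
- Product: 7 ((2R,3S)-2,3-bis[(benzyloxy)methyl]-4-nitrobutanal, the syn adduct)
- Conditions: 6 (10 mol %), PhCO2H (10 mol %), toluene, 0 °C, 24 h. The crude aldehyde is taken on immediately.
- Reagents that add atoms: none besides the reactants
- Why: enamine-catalyzed Michael addition (Hayashi–Jørgensen). The bulky silyloxy-diaryl group shields one enamine face, and a synclinal transition state gives the syn adduct. This sets both future THF C3/C4 stereocenters. The syn (2R,3S) open-chain adduct corresponds to the C2-symmetric (R,R) bis-acetal and therefore to the trans-3,4 ring.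

**Step 4**
- Reactants: 7
- Product: 8 ((2R,3S)-2,3-bis[(benzyloxy)methyl]-1,1-dimethoxy-4-nitrobutane)
- Conditions: HC(OMe)3 (3 equiv), TsOH·H2O (5 mol %), MeOH, 0 °C → rt, 2 h
- Reagents that add atoms: trimethyl orthoformate, COC(OC)OC; methanol, CO
- Why: acetalization fixes the epimerizable α-stereocenter and protects the aldehyde from the base used in step 5.

**Step 5**
- Reactants: 8
- Product: 9 ((2R,3R)-2,3-bis[(benzyloxy)methyl]-1,1,4,4-tetramethoxybutane, C2-symmetric)
- Conditions: (i) NaOMe (1.05 equiv), MeOH, 0 °C, 20 min; (ii) the nitronate solution is added to H2SO4 (5 equiv)/MeOH at −30 °C, warmed to 0 °C, then NaHCO3 quench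
- Reagents that add atoms: methanol, CO
- Why: Nef reaction in anhydrous methanol converts CH2NO2 directly to the dimethyl acetal. The stereocenters are untouched: the carbon β to the nitro group is not acidic, and the acetal-bearing carbon cannot enolize.

**Step 6**
- Reactants: 9, 10 (2,6-dimethoxyphenol, 2.6 equiv)
- Product: 11 ((2S,3R,4R,5S)-2,5-bis(4-hydroxy-3,5-dimethoxyphenyl)-3,4-bis[(benzyloxy)methyl]tetrahydrofuran)
- Conditions: HNTf2 (10 mol %), H2O (1.0 equiv), CH2Cl2/MeNO2 4:1 (0.02 M), 0 °C → rt, 16 h
- Reagents that add atoms: water, O (net: 9 + 2 ArH + H2O → 11 + 4 MeOH; C40H56O13 → C36H40O9 + 4 CH4O)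
- Why: Proposed new method: the acid ionizes one dimethyl acetal, and the oxocarbenium is arylated by syringol para to OH (Friedel–Crafts). The resulting p-hydroxybenzylic methyl ether ionizes to a quinone-methide-type cation and is captured by water as the benzylic alcohol. The second acetal ionizes, and the benzylic hydroxyl closes the five-membered ring (5-exo etherification) to a 2-aryl-5-methoxytetrahydrofuran. Ionization of this gives a cyclic oxocarbenium that is arylated a second time. The p-hydroxybenzylic C–O bonds ionize reversibly, so C2 and C5 equilibrate to the all-trans isomer while C3/C4 stay fixed. The closest known reactions are acid-catalyzed Friedel–Crafts C-arylation of acetals and lactols (C-aryl glycoside type) and cyclodehydration of 1,4-diols to THFs.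

**Step 7**
- Reactants: 11
- Product: 12 (Huazhongilexin)
- Conditions: H2 (1 atm), 20% Pd(OH)2/C, EtOAc/MeOH 1:1, rt, 2–3 h (monitor closely)
- Reagents that add atoms: none (H2 adds only hydrogen; toluene is lost)
- Why: hydrogenolysis of the two primary benzyl ethers releases the CH2OH groups. The aryl methyl ethers, the free phenols and all stereocenters are unaffected. The product is C22H28O9.

**Compound list**

1 | 2-(Benzyloxy)acetaldehyde | O=CCOCc1ccccc1 | starting material
2 | Nitromethane | C[N+](=O)[O-] | starting material
3 | (±)-1-(Benzyloxy)-3-nitropropan-2-ol | OC(COCc1ccccc1)C[N+](=O)[O-] | intermediate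
4 | (E)-{[(3-Nitroprop-2-en-1-yl)oxy]methyl}benzene | [O-][N+](=O)/C=C/COCc1ccccc1 | intermediate
5 | 3-(Benzyloxy)propanal | O=CCCOCc1ccccc1 | starting material
6 | (R)-2-[Diphenyl(trimethylsilyloxy)methyl]pyrrolidine (organocatalyst) | C[Si](C)(C)OC(c1ccccc1)(c1ccccc1)[C@H]1CCCN1 | starting material
7 | (2R,3S)-2,3-Bis[(benzyloxy)methyl]-4-nitrobutanal | O=C[C@@H](COCc1ccccc1)[C@H](COCc1ccccc1)C[N+](=O)[O-] | intermediate
8 | (2R,3S)-2,3-Bis[(benzyloxy)methyl]-1,1-dimethoxy-4-nitrobutane | COC(OC)[C@@H](COCc1ccccc1)[C@H](COCc1ccccc1)C[N+](=O)[O-] | intermediate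
9 | (2R,3R)-2,3-Bis[(benzyloxy)methyl]-1,1,4,4-tetramethoxybutane | COC(OC)[C@@H](COCc1ccccc1)[C@H](COCc1ccccc1)C(OC)OC | intermediate
10 | 2,6-Dimethoxyphenol | COc1cccc(OC)c1O | starting material
11 | (2S,3R,4R,5S)-2,5-Bis(4-hydroxy-3,5-dimethoxyphenyl)-3,4-bis[(benzyloxy)methyl]tetrahydrofuran | COc1cc([C@H]2O[C@H](c3cc(OC)c(O)c(OC)c3)[C@@H](COCc4ccccc4)[C@@H]2COCc5ccccc5)cc(OC)c1O | intermediate
12 | Huazhongilexin | COc1cc([C@H]2O[C@H](c3cc(OC)c(O)c(OC)c3)[C@@H](CO)[C@@H]2CO)cc(OC)c1O | target

**Total steps:** 7. **Longest linear sequence:** 7 steps (1 → 3 → 4 → 7 → 8 → 9 → 11 → 12).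

**Three steps most likely to fail**
1. **Step 6 (proposed new method).** Risks are diarylation at a single benzylic carbon (bisphenol formation), O- or ortho-alkylation of syringol, incomplete cyclization, and a poor all-trans ratio. Enol-ether formation from an oxocarbenium could also epimerize C3/C4 and erode ee.
   - Fallback (known chemistry): hydrolyze 9 to the dialdehyde and add 2 equiv of 4-benzyloxy-3,5-dimethoxyphenyllithium. Then cyclodehydrate the resulting 1,4-diol with TsOH to the all-trans THF. Hydrogenolysis in step 7 then removes all benzyl groups.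
2. **Step 3.** The donor is a β-alkoxy aldehyde, which can eliminate to acrolein, and the acceptor is a less reactive alkyl nitroalkene. This could give low yield, dr or ee.
   - Fallback (different approach): Evans auxiliary route. Use the N-[3-(benzyloxy)propanoyl] oxazolidinone, form its Ti enolate, and carry out oxidative homocoupling to the C2-symmetric succinyl bis-imide. Then reduce with LiBH4, oxidize with DMP to the dialdehyde, and acetalize to give 9.
3. **Step 7.** Hydrogenolysis could also cleave the electron-rich benzylic THF C–O bonds.
   - Fallback (different mechanism): remove the benzyl ethers non-reductively with BCl3·SMe2, or BCl3 with pentamethylbenzene as cation scavenger, at −78 °C. If that is unselective, rerun the sequence with TBDPS-protected primary hydroxyls and deprotect with TBAF.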